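**Retrosynthetic overview**

1. The target is an isoflavanone, reached from its bis-TIPS ether 18 by fluoride desilylation only. The pyranone ring C is disconnected at C2–O1 by a retro-oxa-Michael to the achiral 2'-hydroxy α-aryl enone 16. The forward closure also sets C3 by enantioselective protonation.
2. Enabling feature: in ring C, O1 sits on the A-ring carbon ortho to the C4 ketone and is bound to an unsubstituted C2H2 that is β to this ketone. C3 is the α-carbon and carries only H and the B-ring aryl. One enone (C3=C2) therefore accounts for both the C2–O1 bond and the sole, enolisable stereocentre.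
3. Enone 16 comes from deoxybenzoin 13 by Mannich methylenation (introduces C2) and removal of the 2'-O-MOM group. 13 comes from Pd-catalysed α-arylation of acetophenone 3 with bromochromene 12 (C3–C1' bond).
4. Ring order: the dimethylpyran ring of the chromene is made first (propargyl ether Claisen cascade, step 6) and the pyranone ring C last (step 10). Both benzene rings are purchased.

Key step: step 10

Assumption: the sense of induction of the cinchona squaramide cannot be assigned in advance. One calibration run settles the choice of pseudo-enantiomer for the (S) product.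

**Route**

Step 1
Reactants: 1 2',4'-dihydroxy-6'-methoxyacetophenone
Product: 2 1-[2-hydroxy-6-methoxy-4-(triisopropylsilyloxy)phenyl]ethan-1-one
Conditions: TIPSCl (1.05 equiv), imidazole, DMF, 0 °C to rt
Reagents that add atoms: chlorotriisopropylsilane (TIPSCl), CC(C)[Si](Cl)(C(C)C)C(C)C
Why: Selective O-silylation should occur at the free 4'-OH because the 2'-OH is deactivated by its hydrogen bond to the ketone.

Step 2
Reactants: 2 1-[2-hydroxy-6-methoxy-4-(triisopropylsilyloxy)phenyl]ethan-1-one
Product: 3 1-[2-methoxy-6-(methoxymethoxy)-4-(triisopropylsilyloxy)phenyl]ethan-1-one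
Conditions: MOMCl, i-Pr2NEt, DMAP (cat.), CH2Cl2, 40 °C
Reagents that add atoms: chloromethyl methyl ether (MOMCl), COCCl
Why: O-alkylation of the remaining chelated phenol with MOMCl under amine base gives a base-stable acetal and avoids the metal phenoxides that could cause silyl transfer.

Step 3
Reactants: 4 5-bromo-2-hydroxybenzaldehyde; 5 3-chloro-3-methylbut-1-yne
Product: 6 5-bromo-2-[(2-methylbut-3-yn-2-yl)oxy]benzaldehyde
Conditions: K2CO3, KI (cat.), CuI (cat.), acetone, 60 °C
Reagents that add atoms: none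
Why: Copper-assisted O-propargylation of a phenol with a tertiary propargylic chloride is the standard entry to aryl 1,1-dimethylpropargyl ethers.

Step 4
Reactants: 6 5-bromo-2-[(2-methylbut-3-yn-2-yl)oxy]benzaldehyde
Product: 8 5-bromo-2-[(2-methylbut-3-yn-2-yl)oxy]phenol, via aryl formate 7 (not isolated)
Conditions: mCPBA, CH2Cl2, rt; aq. NaHCO3 wash; then K2CO3 (cat.), MeOH, rt
Reagents that add atoms: meta-chloroperoxybenzoic acid (mCPBA), O=C(OO)c1cccc(Cl)c1
Why: Dakin-type Baeyer–Villiger oxidation of the ortho-alkoxy benzaldehyde (aryl migration) followed by methanolysis of the formate should give the phenol, and the terminal alkyne is inert to the peracid, which is why the oxidation precedes chromene formation.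

Step 5
Reactants: 8 5-bromo-2-[(2-methylbut-3-yn-2-yl)oxy]phenol
Product: 9 {5-bromo-2-[(2-methylbut-3-yn-2-yl)oxy]phenoxy}triisopropylsilane
Conditions: TIPSCl, imidazole, DMF, 40 °C
Reagents that add atoms: chlorotriisopropylsilane (TIPSCl), CC(C)[Si](Cl)(C(C)C)C(C)C
Why: Silylation of the phenol gives a heat-, base- and acid-tolerant ether and blocks that ortho position for the rearrangement to come.

Step 6
Reactants: 9 {5-bromo-2-[(2-methylbut-3-yn-2-yl)oxy]phenoxy}triisopropylsilane
Product: 12 6-bromo-2,2-dimethyl-8-(triisopropylsilyloxy)-2H-chromene, via allenylphenol 10 (not isolated), via o-quinone methide 11 (not isolated)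
Conditions: PhNEt2, 180 °C
Reagents that add atoms: none
Why: Aromatic propargyl Claisen rearrangement to the only free ortho carbon, then 1,5-hydrogen shift and 6π-oxa-electrocyclisation, is the classical thermal cascade to 2,2-dimethyl-2H-chromenes.

Step 7
Reactants: 3 1-[2-methoxy-6-(methoxymethoxy)-4-(triisopropylsilyloxy)phenyl]ethan-1-one; 12 6-bromo-2,2-dimethyl-8-(triisopropylsilyloxy)-2H-chromene
Product: 13 2-[2,2-dimethyl-8-(triisopropylsilyloxy)-2H-chromen-6-yl]-1-[2-methoxy-6-(methoxymethoxy)-4-(triisopropylsilyloxy)phenyl]ethan-1-one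
Conditions: Pd2(dba)3 (2 mol%), XPhos (5 mol%), K3PO4, toluene, 90 °C; 3 in slight excess
Reagents that add atoms: none
Why: Pd-catalysed α-arylation of a methyl ketone enolate with an aryl bromide (Buchwald–Hartwig type) should give the deoxybenzoin, with the bulky ligand favouring mono-arylation and the weak phosphate base sparing the aryl silyl ethers.

Step 8
Reactants: 13 2-[2,2-dimethyl-8-(triisopropylsilyloxy)-2H-chromen-6-yl]-1-[2-methoxy-6-(methoxymethoxy)-4-(triisopropylsilyloxy)phenyl]ethan-1-one
Product: 15 2-[2,2-dimethyl-8-(triisopropylsilyloxy)-2H-chromen-6-yl]-1-[2-methoxy-6-(methoxymethoxy)-4-(triisopropylsilyloxy)phenyl]prop-2-en-1-one, via Mannich base 14 (not isolated)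
Conditions: CH2(NMe2)2, Ac2O, DMF, rt to 60 °C
Reagents that add atoms: bis(dimethylamino)methane, CN(C)CN(C)C
Why: Mannich reaction of the acidic benzylic CH2 with the iminium acetate generated in situ, followed by E1cB loss of dimethylamine, is the established α-methylenation of deoxybenzoins to 1,2-diarylpropenones.

Step 9
Reactants: 15 2-[2,2-dimethyl-8-(triisopropylsilyloxy)-2H-chromen-6-yl]-1-[2-methoxy-6-(methoxymethoxy)-4-(triisopropylsilyloxy)phenyl]prop-2-en-1-one
Product: 16 2-[2,2-dimethyl-8-(triisopropylsilyloxy)-2H-chromen-6-yl]-1-[2-hydroxy-6-methoxy-4-(triisopropylsilyloxy)phenyl]prop-2-en-1-one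
Conditions: NaHSO4·SiO2, moist CH2Cl2, rt; used at once
Reagents that add atoms: none
Why: Mild heterogeneous acid hydrolysis of the phenolic MOM acetal should leave the acid-stable aryl TIPS ethers and the chromene intact, and the freed 2'-OH is held in a non-cyclising rotamer by its hydrogen bond to the ketone.

Step 10
Reactants: 16 2-[2,2-dimethyl-8-(triisopropylsilyloxy)-2H-chromen-6-yl]-1-[2-hydroxy-6-methoxy-4-(triisopropylsilyloxy)phenyl]prop-2-en-1-one
Product: 18 (3S)-3-[2,2-dimethyl-8-(triisopropylsilyloxy)-2H-chromen-6-yl]-5-methoxy-7-(triisopropylsilyloxy)chroman-4-one, via enol 17 (not isolated)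
Conditions: quinine- or quinidine-derived 3,5-bis(trifluoromethyl)phenyl squaramide (10 mol%, the pseudo-enantiomer that gives 3S), toluene, 4 Å MS, −30 °C; then rapid filtration through silica
Reagents that add atoms: none
Why: Proposed new method: the quinuclidine nitrogen of the catalyst takes the 2'-OH proton while the squaramide N–H pair binds the enone carbonyl, so that the phenoxide adds to the terminal CH2 of the α-aryl enone in a 6-endo-trig oxa-Michael closure that forms the C2–O1 bond and ring C and gives the catalyst-bound enol(ate) 17. The quinuclidinium then returns the proton to one face of C3 (enantioselective protonation), which sets the only stereocentre as (S) purely under catalyst control, since the substrate has no other stereogenic element. The closest known reaction types are the racemic amine-mediated cyclisation of 2'-hydroxy-α-methylenedeoxybenzoins to isoflavanones, cinchona urea/thiourea-catalysed intramolecular oxa-Michael additions of phenols to enones, and bifunctional-catalyst tandem hetero-Michael addition/enantioselective protonation of α-aryl acrylates and α-aryl vinyl ketones. The step needs the catalysed path to outrun uncatalysed cyclisation, which the internal OH···O=C hydrogen bond of the salicyloyl unit, the non-polar solvent and the low temperature should secure; it needs a single acidic, nucleophilic phenol, which the TIPS ethers on the 4'-O and on the chromene 8-O secure; and it needs the α-aryl ketone product not to epimerise, which the weak amine at low loading, −30 °C and prompt removal of the catalyst should secure. Regiochemistry is not at stake because the unsubstituted enone terminus allows only the 6-endo mode.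

Step 11
Reactants: 18 (3S)-3-[2,2-dimethyl-8-(triisopropylsilyloxy)-2H-chromen-6-yl]-5-methoxy-7-(triisopropylsilyloxy)chroman-4-one
Product: 19 (3S)-7-hydroxy-3-(8-hydroxy-2,2-dimethyl-2H-chromen-6-yl)-5-methoxychroman-4-one
Conditions: TBAF/AcOH (1:1), THF, 0 °C to rt
Reagents that add atoms: none
Why: Acetic acid-buffered fluoride cleavage of aryl silyl ethers is non-basic, so the base-sensitive C3 stereocentre, the methyl ether and the chromene should be untouched.

**Compound list**

1 | 2',4'-dihydroxy-6'-methoxyacetophenone | CC(=O)c1c(O)cc(O)cc1OC | starting material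
2 | 1-[2-hydroxy-6-methoxy-4-(triisopropylsilyloxy)phenyl]ethan-1-one | CC(=O)c1c(O)cc(O[Si](C(C)C)(C(C)C)C(C)C)cc1OC | intermediate
3 | 1-[2-methoxy-6-(methoxymethoxy)-4-(triisopropylsilyloxy)phenyl]ethan-1-one | CC(=O)c1c(OCOC)cc(O[Si](C(C)C)(C(C)C)C(C)C)cc1OC | intermediate
4 | 5-bromo-2-hydroxybenzaldehyde | O=Cc1cc(Br)ccc1O | starting material
5 | 3-chloro-3-methylbut-1-yne | C#CC(C)(C)Cl | starting material
6 | 5-bromo-2-[(2-methylbut-3-yn-2-yl)oxy]benzaldehyde | O=Cc1cc(Br)ccc1OC(C)(C)C#C | intermediate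
7 | 5-bromo-2-[(2-methylbut-3-yn-2-yl)oxy]phenyl formate | O=COc1cc(Br)ccc1OC(C)(C)C#C | intermediate
8 | 5-bromo-2-[(2-methylbut-3-yn-2-yl)oxy]phenol | Oc1cc(Br)ccc1OC(C)(C)C#C | intermediate
9 | {5-bromo-2-[(2-methylbut-3-yn-2-yl)oxy]phenoxy}triisopropylsilane | CC(C)[Si](Oc1cc(Br)ccc1OC(C)(C)C#C)(C(C)C)C(C)C | intermediate
10 | 4-bromo-2-(3-methylbuta-1,2-dien-1-yl)-6-(triisopropylsilyloxy)phenol | CC(C)=C=Cc1cc(Br)cc(O[Si](C(C)C)(C(C)C)C(C)C)c1O | intermediate
11 | 4-bromo-6-(3-methylbut-2-en-1-ylidene)-2-(triisopropylsilyloxy)cyclohexa-2,4-dien-1-one | CC(C)=CC=C1C=C(Br)C=C(O[Si](C(C)C)(C(C)C)C(C)C)C1=O | intermediate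
12 | 6-bromo-2,2-dimethyl-8-(triisopropylsilyloxy)-2H-chromene | CC1(C)C=Cc2cc(Br)cc(O[Si](C(C)C)(C(C)C)C(C)C)c2O1 | intermediate
13 | 2-[2,2-dimethyl-8-(triisopropylsilyloxy)-2H-chromen-6-yl]-1-[2-methoxy-6-(methoxymethoxy)-4-(triisopropylsilyloxy)phenyl]ethan-1-one | COCOc1cc(O[Si](C(C)C)(C(C)C)C(C)C)cc(OC)c1C(=O)Cc1cc(O[Si](C(C)C)(C(C)C)C(C)C)c2OC(C)(C)C=Cc2c1 | intermediate
14 | racemic 3-(dimethylamino)-2-[2,2-dimethyl-8-(triisopropylsilyloxy)-2H-chromen-6-yl]-1-[2-methoxy-6-(methoxymethoxy)-4-(triisopropylsilyloxy)phenyl]propan-1-one | COCOc1cc(O[Si](C(C)C)(C(C)C)C(C)C)cc(OC)c1C(=O)C(CN(C)C)c1cc(O[Si](C(C)C)(C(C)C)C(C)C)c2OC(C)(C)C=Cc2c1 | intermediate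
15 | 2-[2,2-dimethyl-8-(triisopropylsilyloxy)-2H-chromen-6-yl]-1-[2-methoxy-6-(methoxymethoxy)-4-(triisopropylsilyloxy)phenyl]prop-2-en-1-one | COCOc1cc(O[Si](C(C)C)(C(C)C)C(C)C)cc(OC)c1C(=O)C(=C)c1cc(O[Si](C(C)C)(C(C)C)C(C)C)c2OC(C)(C)C=Cc2c1 | intermediate
16 | 2-[2,2-dimethyl-8-(triisopropylsilyloxy)-2H-chromen-6-yl]-1-[2-hydroxy-6-methoxy-4-(triisopropylsilyloxy)phenyl]prop-2-en-1-one | COc1cc(O[Si](C(C)C)(C(C)C)C(C)C)cc(O)c1C(=O)C(=C)c1cc(O[Si](C(C)C)(C(C)C)C(C)C)c2OC(C)(C)C=Cc2c1 | intermediate
17 | 3-[2,2-dimethyl-8-(triisopropylsilyloxy)-2H-chromen-6-yl]-5-methoxy-7-(triisopropylsilyloxy)-2H-chromen-4-ol | COc1cc(O[Si](C(C)C)(C(C)C)C(C)C)cc2c1C(O)=C(c1cc(O[Si](C(C)C)(C(C)C)C(C)C)c3c(c1)C=CC(C)(C)O3)CO2 | intermediate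
18 | (3S)-3-[2,2-dimethyl-8-(triisopropylsilyloxy)-2H-chromen-6-yl]-5-methoxy-7-(triisopropylsilyloxy)chroman-4-one | COc1cc(O[Si](C(C)C)(C(C)C)C(C)C)cc2c1C(=O)[C@@H](c1cc(O[Si](C(C)C)(C(C)C)C(C)C)c3c(c1)C=CC(C)(C)O3)CO2 | intermediate
19 | (3S)-7-hydroxy-3-(8-hydroxy-2,2-dimethyl-2H-chromen-6-yl)-5-methoxychroman-4-one | COc1cc(O)cc2c1C(=O)[C@@H](c1cc(O)c3c(c1)C=CC(C)(C)O3)CO2 | target

**Summary**

Total step count: 11. Longest linear sequence: 9 steps (steps 3 to 11, from 4 and 5).

Steps most likely to fail: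

1. Step 10 (Proposed new method). The protonation of the enol(ate) may show poor facial discrimination, uncatalysed cyclisation may compete, or the amine catalyst may slowly epimerise the product. The fallback uses known chemistry and sets out from 16. Triethylamine (cat.) in CH2Cl2 at rt should close the ring without stereocontrol to racemic 3-[2,2-dimethyl-8-(triisopropylsilyloxy)-2H-chromen-6-yl]-5-methoxy-7-(triisopropylsilyloxy)chroman-4-one F1. Noyori–Ikariya transfer hydrogenation with RuCl(p-cymene)[(S,S)-TsDPEN] in HCO2H/Et3N (5:2) at 40 °C should then operate as a dynamic kinetic resolution, because C3 epimerises under these conditions, and give the cis alcohol (3S,4S)-3-[2,2-dimethyl-8-(triisopropylsilyloxy)-2H-chromen-6-yl]-5-methoxy-7-(triisopropylsilyloxy)chroman-4-ol F2. Dess–Martin periodinane with NaHCO3 in CH2Cl2 at 0 °C should reoxidise C4 without touching C3, and the route is rejoined at 18.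

2. Step 9. The acid used to remove the MOM group may trigger premature, non-selective ring closure, or the unmasked vinyl ketone may oligomerise. The fallback sets out from 13 and abandons isolation of the hydroxy enone. The MOM group is removed at the deoxybenzoin stage (NaHSO4·SiO2, CH2Cl2) to give 2-[2,2-dimethyl-8-(triisopropylsilyloxy)-2H-chromen-6-yl]-1-[2-hydroxy-6-methoxy-4-(triisopropylsilyloxy)phenyl]ethan-1-one F3. The classical one-pot methylenation–cyclisation with paraformaldehyde and diethylamine (THF/MeOH, 60 °C) should then give the racemic isoflavanone F1 described above. This is carried through the same dynamic kinetic resolution and reoxidation via the cis alcohol F2, and the route is rejoined at 18.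

3. Step 7. The more acidic product CH2 may be arylated a second time, the hindered ketone enolate may couple slowly, or the base may strip the 4'-silyl ether at 90 °C. The fallback reverses the polarity of the ketone α-carbon and sets out from 3 and 12. Ketone 3 is converted (LiHMDS, TMSCl, THF, −78 °C) to the silyl enol ether {1-[2-methoxy-6-(methoxymethoxy)-4-(triisopropylsilyloxy)phenyl]ethenyloxy}trimethylsilane F4. NBS in THF at −78 °C should brominate it to 2-bromo-1-[2-methoxy-6-(methoxymethoxy)-4-(triisopropylsilyloxy)phenyl]ethan-1-one F5 without ring bromination. Bromide 12 is converted by Miyaura borylation (B2pin2, Pd(dppf)Cl2, KOAc, dioxane, 80 °C) to 2-[2,2-dimethyl-8-(triisopropylsilyloxy)-2H-chromen-6-yl]-4,4,5,5-tetramethyl-1,3,2-dioxaborolane F6. Suzuki–Miyaura coupling of F5 with F6 (Pd(PPh3)4, K3PO4, THF/H2O, 60 °C) should give the deoxybenzoin, and the route is rejoined at 13.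

**Further compounds**

F1 | step 10 | racemic 3-[2,2-dimethyl-8-(triisopropylsilyloxy)-2H-chromen-6-yl]-5-methoxy-7-(triisopropylsilyloxy)chroman-4-one | COc1cc(O[Si](C(C)C)(C(C)C)C(C)C)cc2c1C(=O)C(c1cc(O[Si](C(C)C)(C(C)C)C(C)C)c3c(c1)C=CC(C)(C)O3)CO2
F2 | step 10 | (3S,4S)-3-[2,2-dimethyl-8-(triisopropylsilyloxy)-2H-chromen-6-yl]-5-methoxy-7-(triisopropylsilyloxy)chroman-4-ol | COc1cc(O[Si](C(C)C)(C(C)C)C(C)C)cc2c1[C@@H](O)[C@@H](c1cc(O[Si](C(C)C)(C(C)C)C(C)C)c3c(c1)C=CC(C)(C)O3)CO2
F3 | step 9 | 2-[2,2-dimethyl-8-(triisopropylsilyloxy)-2H-chromen-6-yl]-1-[2-hydroxy-6-methoxy-4-(triisopropylsilyloxy)phenyl]ethan-1-one | COc1cc(O[Si](C(C)C)(C(C)C)C(C)C)cc(O)c1C(=O)Cc1cc(O[Si](C(C)C)(C(C)C)C(C)C)c2OC(C)(C)C=Cc2c1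
F4 | step 7 | {1-[2-methoxy-6-(methoxymethoxy)-4-(triisopropylsilyloxy)phenyl]ethenyloxy}trimethylsilane | C=C(O[Si](C)(C)C)c1c(OCOC)cc(O[Si](C(C)C)(C(C)C)C(C)C)cc1OC
F5 | step 7 | 2-bromo-1-[2-methoxy-6-(methoxymethoxy)-4-(triisopropylsilyloxy)phenyl]ethan-1-one | BrCC(=O)c1c(OCOC)cc(O[Si](C(C)C)(C(C)C)C(C)C)cc1OC
F6 | step 7 | 2-[2,2-dimethyl-8-(triisopropylsilyloxy)-2H-chromen-6-yl]-4,4,5,5-tetramethyl-1,3,2-dioxaborolane | CC1(C)C=Cc2cc(B3OC(C)(C)C(C)(C)O3)cc(O[Si](C(C)C)(C(C)C)C(C)C)c2O1
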